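**Retrosynthetic overview**

1. The target comes from C7 oxidation and C16 deselenation of a selenide that is made in one cascade from an 8α,9α-epoxy 7β-acetate carrying a 3-furylethyl chain. Se-triggered furan dearomatization, then an epoxonium and an acetoxonium ion, close the 9,13-ether, create the spiro-dihydrofuran and deliver the acetate to O8.
2. The epoxide comes from an 8(9)-ene 7β-acetate, made by 1,3-transposition of the tertiary allylic alcohol from furylethyl Grignard addition to a tricyclic enone lactone.
3. The enone lactone comes from C6 reduction, C4 methylation and lactonization of a trans-fused ene-dione ester.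
4. Key step: the bicyclic core comes from a Michael–alkylation annulation of the enolate of methyl 5-bromopentanoate onto a C2-symmetric quinone monoketal (from 2,6-dimethylphenol by oxidative dearomatization). It desymmetrizes the dienone and builds ring A with the C10 quaternary centre.
5. Ring order: ring B (from the arene), ring A, γ-lactone, then tetrahydrofuran and dihydrofuran together.

Assumption and convention: 2-(furan-3-yl)ethanol is taken as a catalogue building block; bicyclic and later compounds are named with labdane numbering (decalin C1–C10, C17 on C8, C18/C19 on C4, C20 on C10; β is the face of C20).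

**Route**

Step 1
Reactants: 1 2,6-dimethylphenol
Product: 2 4,4-dimethoxy-2,6-dimethylcyclohexa-2,5-dien-1-one
Conditions: PhI(OAc)2 (2.1 equiv), MeOH, 0 → 25 °C
Reagents that add atoms: methanol (CO)
Why: Twofold oxidative dearomatization of a para-unsubstituted phenol in methanol (phenol to 4-methoxyphenol to para-quinone monoketal) is an established hypervalent-iodine reaction and breaks the aromaticity of the feedstock without creating a stereocenter.

Step 2
Reactants: 2 4,4-dimethoxy-2,6-dimethylcyclohexa-2,5-dien-1-one; 3 (1S,2S)-1,2-diphenylethane-1,2-diol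
Product: 4 (2S,3S)-7,9-dimethyl-2,3-diphenyl-1,4-dioxaspiro[4.5]deca-6,9-dien-8-one
Conditions: BF3·OEt2 (0.3 equiv), DME, 25 °C
Reagents that add atoms: none
Why: Acid-catalysed transketalization exchanges two methanol for the diol, and because the diol is C2-symmetric the spiro carbon is not a stereocenter, the two enone arms stay homotopic and only their faces become diastereotopic.

Step 3
Reactants: 4 (2S,3S)-7,9-dimethyl-2,3-diphenyl-1,4-dioxaspiro[4.5]deca-6,9-dien-8-one; 5 methyl 5-bromopentanoate
Product: 8 methyl 8,10β-dimethyl-9-oxo-5βH-decal-7-ene-4-carboxylate 6-[(1S,2S)-1,2-diphenylethylene ketal] (cis-fused; C4 epimers), via lithium ester enolate 6 (not isolated), via lithium dienolate Michael adduct 7 (not isolated)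
Conditions: LiN(iPr)2 (1.05 equiv), THF, −78 °C; add 5, then 4, −78 → −30 °C; DMPU, → 25 °C
Reagents that add atoms: none
Why: Michael-initiated ring closure in which the ester enolate adds 1,4 (the carbonyl is flanked by two methyl-bearing carbons) to C5 on the α face, the face not covered by the phenyl of the (S,S)-dioxolane, and the resulting cross-conjugated ketone enolate is alkylated at C10 by the tethered bromide (6-exo-tet) on the same face, which sets C10 (methyl β) with a cis ring fusion and destroys the C2 symmetry, while C4 forms as an epimer mixture that is re-set in step 6.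

Step 4
Reactants: 8 methyl 8,10β-dimethyl-9-oxo-5βH-decal-7-ene-4-carboxylate 6-[(1S,2S)-1,2-diphenylethylene ketal]
Product: 9 methyl 8,10β-dimethyl-6,9-dioxo-5αH-decal-7-ene-4-carboxylate (trans-fused; C4 epimers)
Conditions: TFA–H2O (9:1), CH2Cl2, 0 → 25 °C; then DBU (0.2 equiv), CH2Cl2, 25 °C
Reagents that add atoms: water (O)
Why: Ketal hydrolysis unveils the C6 ketone and base-mediated enolization epimerizes C5 to the more stable trans-fused ene-dione (the behaviour known for angular-methyl quinone Diels–Alder adducts), while the quaternary C10 cannot epimerize or aromatize.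

Step 5
Reactants: 9 methyl 8,10β-dimethyl-6,9-dioxo-5αH-decal-7-ene-4-carboxylate
Product: 10 methyl 6β-hydroxy-8,10β-dimethyl-9-oxo-5αH-decal-7-ene-4-carboxylate (C4 epimers)
Conditions: NaBH4, CeCl3·7H2O, MeOH, −78 °C
Reagents that add atoms: none
Why: Luche 1,2-reduction takes the less hindered C6 carbonyl (C9 sits between the quaternary C10 and the methyl-bearing C8) and hydride arrives from the α face opposite the axial C20 methyl, giving the axial 6β-alcohol.

Step 6
Reactants: 10 methyl 6β-hydroxy-8,10β-dimethyl-9-oxo-5αH-decal-7-ene-4-carboxylate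
Product: 11 9-oxo-11,12,13,14,15,16-hexanorlabd-7-en-19,6β-olide
Conditions: KN(SiMe3)2 (2.3 equiv), THF, −78 °C; MeI (1.2 equiv), −78 → 25 °C
Reagents that add atoms: iodomethane (CI)
Why: Enolate alkylation then lactonization, in which the ester enolate (either C4 epimer converges) is methylated from the equatorial α face away from the 1,3-syn-axial C20 methyl, as in podocarpate-type alkylations, so the ester ends axial (β) and is closed to the γ-lactone by the 6β-alkoxide on warming; the enone has no enolizable position once O6 is an alkoxide.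

Step 7
Reactants: 12 2-(furan-3-yl)ethanol
Product: 13 3-(2-bromoethyl)furan
Conditions: CBr4, PPh3, CH2Cl2, 0 °C
Reagents that add atoms: carbon tetrabromide (BrC(Br)(Br)Br)
Why: Appel bromination of a primary alcohol under neutral conditions that leave the furan untouched.

Step 8
Reactants: 11 9-oxo-11,12,13,14,15,16-hexanorlabd-7-en-19,6β-olide; 13 3-(2-bromoethyl)furan
Product: 15 15,16-epoxy-9β-hydroxy-9-epi-labda-7,13(16),14-trien-19,6β-olide (side chain α on C9), via Grignard reagent 14 (not isolated)
Conditions: Mg, THF, 25 °C; then 11, LaCl3·2LiCl (1 equiv), THF, −78 → 0 °C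
Reagents that add atoms: none
Why: Lanthanum-assisted Grignard 1,2-addition to the hindered enone carbonyl outruns reduction, conjugate addition and attack on the lactone, and occurs from the α face anti to C20 (9β-OH), a configuration that is erased in step 9.

Step 9
Reactants: 15 15,16-epoxy-9β-hydroxy-9-epi-labda-7,13(16),14-trien-19,6β-olide
Product: 17 7β-acetoxy-15,16-epoxylabda-8,13(16),14-trien-19,6β-olide, via 7β-allylic alcohol 16 (not isolated)
Conditions: Ph3SiOReO3 (5 mol %), Et2O, −50 → 0 °C; then Et3N, Ac2O, DMAP (cat.), 0 → 25 °C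
Reagents that add atoms: acetic anhydride (CC(=O)OC(C)=O)
Why: Perrhenate-catalysed 1,3-transposition of the allylic alcohol (suprafacial [3,3] shift of the perrhenate ester across the β face) relieves the congested tertiary C9 carbinol and gives the tetrasubstituted 8(9)-alkene with the equatorial 7β-hydroxyl under thermodynamic control, which is acetylated in the same flask.

Step 10
Reactants: 17 7β-acetoxy-15,16-epoxylabda-8,13(16),14-trien-19,6β-olide
Product: 18 7β-acetoxy-8α,9α:15,16-diepoxylabda-13(16),14-dien-19,6β-olide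
Conditions: mCPBA (1.05 equiv), NaHCO3, CH2Cl2, −20 °C
Reagents that add atoms: 3-chloroperoxybenzoic acid (OOC(=O)c1cccc(Cl)c1)
Why: Prilezhaev epoxidation in which the tetrasubstituted alkene reacts much faster than the 3-alkylfuran and is attacked from the α face, because the β face is blocked by C20, the 6β-lactone oxygen and the non-directing 7β-acetate, which fixes the 9α C–O bond.

Step 11
Reactants: 18 7β-acetoxy-8α,9α:15,16-diepoxylabda-13(16),14-dien-19,6β-olide
Product: 21 (13R,16S)-8β-acetoxy-7β-hydroxy-16-(phenylselanyl)-9α,13:15,16-diepoxylabd-14-en-19,6β-olide, via epoxonium chloride 19 (not isolated), via acetoxonium chloride 20 (not isolated)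
Conditions: PhSeCl (1.1 equiv), NaHCO3 (solid), CH2Cl2, −78 → −30 °C; then H2O, 0 °C
Reagents that add atoms: benzeneselenenyl chloride (Cl[Se]c1ccccc1); water (O)
Why: Proposed new method: PhSe+ adds reversibly to the furan α-carbon C16, the oxocarbenium-stabilized cation is captured at C13 by the epoxide oxygen (5-exo) to give an epoxonium ion, the trans 7β-acetate opens this at C8 with inversion to a dioxolanylium ion, and water hydrolyses that to the axial tertiary 8β-acetate and equatorial 7β-alcohol, so that 8β-OAc and 9α-O are set trans-diaxially and the bulky CH(SePh) is placed anti to O9 and on the C8 side of the new tetrahydrofuran instead of facing the quaternary C10 (13R); the closest known reactions are selenonium- or halonium-triggered epoxide-opening cascades, acetoxonium neighbouring-group opening of epoxides and selenoetherification.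

Step 12
Reactants: 21 (13R,16S)-8β-acetoxy-7β-hydroxy-16-(phenylselanyl)-9α,13:15,16-diepoxylabd-14-en-19,6β-olide
Product: 22 (13R)-8β-acetoxy-7β-hydroxy-9α,13:15,16-diepoxylabd-14-en-19,6β-olide
Conditions: Bu3SnH (1.5 equiv), Et3B (cat.), air, toluene, 0 → 25 °C
Reagents that add atoms: none
Why: Radical deselenation in which the stannyl radical abstracts PhSe from the O,Se-acetal and the α-oxy C16 radical is reduced by the tin hydride faster than it can fragment the C13–O bond, so C16 becomes CH2 and no other stereocenter is touched.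

Step 13
Reactants: 22 (13R)-8β-acetoxy-7β-hydroxy-9α,13:15,16-diepoxylabd-14-en-19,6β-olide
Product: 23 (13R)-8β-acetoxy-9α,13:15,16-diepoxy-7-oxolabd-14-en-19,6β-olide (CNP0155227.2)
Conditions: Dess–Martin periodinane, pyridine, CH2Cl2, 0 → 25 °C
Reagents that add atoms: none
Why: Buffered Dess–Martin oxidation converts the secondary 7β-alcohol to the ketone under near-neutral conditions that spare the acid-labile 3-alkoxy-2,3-dihydrofuran, the tertiary acetate and the lactone.

**Compound list**

1 | 2,6-dimethylphenol | Cc1cccc(C)c1O | starting material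
2 | 4,4-dimethoxy-2,6-dimethylcyclohexa-2,5-dien-1-one | COC1(OC)C=C(C)C(=O)C(C)=C1 | intermediate
3 | (1S,2S)-1,2-diphenylethane-1,2-diol | O[C@@H](c1ccccc1)[C@@H](O)c1ccccc1 | starting material
4 | (2S,3S)-7,9-dimethyl-2,3-diphenyl-1,4-dioxaspiro[4.5]deca-6,9-dien-8-one | CC1=CC2(O[C@@H](c3ccccc3)[C@H](c3ccccc3)O2)C=C(C)C1=O | intermediate
5 | methyl 5-bromopentanoate | COC(=O)CCCCBr | starting material
6 | lithium (Z)-5-bromo-1-methoxypent-1-en-1-olate (O–Li trans to the chain; not isolated) | [Li+].CO/C([O-])=C\CCCBr | intermediate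
7 | lithium (2S,3S)-10-(5-bromo-1-methoxy-1-oxopentan-2-yl)-7,9-dimethyl-2,3-diphenyl-1,4-dioxaspiro[4.5]deca-6,8-dien-8-olate (new bond on the α face of labdane C5; not isolated) | [Li+].COC(=O)C(CCCBr)[C@@H]1C(C)=C([O-])C(C)=CC12O[C@@H](c3ccccc3)[C@H](c3ccccc3)O2 | intermediate
8 | methyl 8,10β-dimethyl-9-oxo-5βH-decal-7-ene-4-carboxylate 6-[(1S,2S)-1,2-diphenylethylene ketal] (cis-fused; C4 epimers) | COC(=O)C1CCC[C@]2(C)C(=O)C(C)=CC3(O[C@@H](c4ccccc4)[C@H](c4ccccc4)O3)[C@H]12 | intermediate
9 | methyl 8,10β-dimethyl-6,9-dioxo-5αH-decal-7-ene-4-carboxylate (trans-fused; C4 epimers) | COC(=O)C1CCC[C@]2(C)C(=O)C(C)=CC(=O)[C@@H]12 | intermediate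
10 | methyl 6β-hydroxy-8,10β-dimethyl-9-oxo-5αH-decal-7-ene-4-carboxylate (C4 epimers) | COC(=O)C1CCC[C@]2(C)C(=O)C(C)=C[C@@H](O)[C@@H]12 | intermediate
11 | 9-oxo-11,12,13,14,15,16-hexanorlabd-7-en-19,6β-olide (4α-Me, 5α-H, 10β-Me) | CC1=C[C@H]2OC(=O)[C@@]3(C)CCC[C@@](C)([C@@H]23)C1=O | intermediate
12 | 2-(furan-3-yl)ethanol | OCCc1ccoc1 | starting material
13 | 3-(2-bromoethyl)furan | BrCCc1ccoc1 | intermediate
14 | 2-(furan-3-yl)ethylmagnesium bromide (not isolated) | Br[Mg]CCc1ccoc1 | intermediate
15 | 15,16-epoxy-9β-hydroxy-9-epi-labda-7,13(16),14-trien-19,6β-olide (side chain α on C9) | CC1=C[C@H]2OC(=O)[C@@]3(C)CCC[C@@](C)([C@@H]23)[C@]1(O)CCc1ccoc1 | intermediate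
16 | 15,16-epoxy-7β-hydroxylabda-8,13(16),14-trien-19,6β-olide (not isolated) | O[C@H]1[C@H]2OC(=O)[C@@]3(C)CCC[C@@](C)([C@@H]23)C(CCc4ccoc4)=C1C | intermediate
17 | 7β-acetoxy-15,16-epoxylabda-8,13(16),14-trien-19,6β-olide | CC(=O)O[C@H]1[C@H]2OC(=O)[C@@]3(C)CCC[C@@](C)([C@@H]23)C(CCc4ccoc4)=C1C | intermediate
18 | 7β-acetoxy-8α,9α:15,16-diepoxylabda-13(16),14-dien-19,6β-olide | CC(=O)O[C@H]1[C@H]2OC(=O)[C@@]3(C)CCC[C@@](C)([C@@H]23)[C@]4(CCc5ccoc5)O[C@]14C | intermediate
19 | epoxonium chloride: α-oxygen bonded to C8, C9 and C13, 16-phenylselanyl dihydrofuran formed (not isolated) | CC(=O)O[C@H]1[C@H]2OC(=O)[C@@]3(C)CCC[C@@](C)([C@@H]23)[C@@]4(CC[C@]5(C=CO[C@H]5[Se]c5ccccc5)[O+]46)[C@@]16C.[Cl-] | intermediate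
20 | 7β,8β-acetoxonium (2-methyl-1,3-dioxolan-2-ylium) chloride with the 9α,13-ether closed (not isolated) | C[C+]4O[C@@]1(C)[C@@H](O4)[C@H]2OC(=O)[C@@]3(C)CCC[C@@](C)([C@@H]23)[C@@]12CC[C@]1(C=CO[C@H]1[Se]c1ccccc1)O2.[Cl-] | intermediate
21 | (13R,16S)-8β-acetoxy-7β-hydroxy-16-(phenylselanyl)-9α,13:15,16-diepoxylabd-14-en-19,6β-olide | CC(=O)O[C@@]1(C)[C@@H](O)[C@H]2OC(=O)[C@@]3(C)CCC[C@@](C)([C@@H]23)[C@@]12CC[C@]1(C=CO[C@H]1[Se]c1ccccc1)O2 | intermediate
22 | (13R)-8β-acetoxy-7β-hydroxy-9α,13:15,16-diepoxylabd-14-en-19,6β-olide | CC(=O)O[C@@]1(C)[C@@H](O)[C@H]2OC(=O)[C@@]3(C)CCC[C@@](C)([C@@H]23)[C@@]12CC[C@]1(C=COC1)O2 | intermediate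
23 | (13R)-8β-acetoxy-9α,13:15,16-diepoxy-7-oxolabd-14-en-19,6β-olide; (4S,5R,6S,8R,9S,10S,13R); CNP0155227.2 | CC(=O)O[C@@]1(C)C(=O)[C@H]2OC(=O)[C@@]3(C)CCC[C@@](C)([C@@H]23)[C@@]12CC[C@]1(C=COC1)O2 | target

**Totals and risks**

Total step count: 13. Longest linear sequence: 12 (steps 1–6 and 8–13, from 2,6-dimethylphenol).

Steps most likely to fail:

Step 3. The hard ester enolate may add 1,2, the ring closure may be slow, or the remote phenyl groups may give low facial selectivity; the sense of induction rests on a steric model, and the antipodal diol is equally available. Fallback: set out from 4 with the soft nucleophile dimethyl 2-(3-bromopropyl)malonate and Cs2CO3 in DMF. Reversible Michael addition followed by the same intramolecular alkylation gives the gem-diester annulation product F1. Krapcho demethoxycarbonylation (LiCl, wet DMSO, 150 °C) then returns to the route at 8.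

Step 9. The perrhenate conditions may ionize the allylic system toward diene formation or Friedel–Crafts capture by the furan. Fallback: set out from 15 and use an oxidative transposition with 4-acetamido-2,2,6,6-tetramethyl-1-oxopiperidinium tetrafluoroborate in MeCN to give the 7-oxo-8(9)-ene lactone F2. Luche reduction (axial hydride from the α face) gives the 7β-alcohol 16, and acetylation as in the route rejoins at 17.

Step 11. Rearomatization of the selenylated furan cation by proton loss, or acyl migration in the orthoacid, may beat the relay. Fallback: set out from 18 and open the epoxide first with a Lewis acid (BF3·OEt2 cat., wet CH2Cl2, −78 °C), again with 7β-acetate participation, to give 8β-acetoxy-7β,9α-dihydroxy-15,16-epoxylabda-13(16),14-dien-19,6β-olide F3. A separate selenoetherification (PhSeCl, pyridine, CH2Cl2, −78 °C) then closes the free 9α-hydroxyl onto C13 and rejoins the route at 21.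

**Further compounds**

F1 | step 3 | dimethyl 8,10β-dimethyl-9-oxo-5βH-decal-7-ene-4,4-dicarboxylate 6-[(1S,2S)-1,2-diphenylethylene ketal] | COC(=O)C1(C(=O)OC)CCC[C@]2(C)C(=O)C(C)=CC3(O[C@@H](c4ccccc4)[C@H](c4ccccc4)O3)[C@H]12
F2 | step 9 | 15,16-epoxy-7-oxolabda-8,13(16),14-trien-19,6β-olide | O=C1[C@H]2OC(=O)[C@@]3(C)CCC[C@@](C)([C@@H]23)C(CCc4ccoc4)=C1C
F3 | step 11 | 8β-acetoxy-7β,9α-dihydroxy-15,16-epoxylabda-13(16),14-dien-19,6β-olide | CC(=O)O[C@@]1(C)[C@@H](O)[C@H]2OC(=O)[C@@]3(C)CCC[C@@](C)([C@@H]23)[C@@]1(O)CCc1ccoc1
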